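Atoms carry labdane locants (ring A: C1–C5, C10; ring B: C5–C10; C11–C16: spiro side chain). The route rests on cutting ring B across C5–C10 and C8–C9. One catalytic enantioselective intramolecular Diels–Alder reaction of an acyclic trienal closes rings A and B together, forms the C5–C10 ring-fusion bond and sets the methyl-bearing quaternary centre C10. It exploits the 1,4-oxygen pattern of ring B: the C6 oxygen is the silyloxy group of the diene, the C9 oxygen arises from the formyl group that activates the dienophile. The precursor is a geranate-derived (E)-3-methyl-2-enal linked by C1–C4 to a (Z)-2-silyloxy-1,3-diene.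

Key step: step 7

Remark: in ring compounds β is the face of the C10 methyl group and α the opposite face; C17 is the methyl group on C8.
Assumption: the (R)-configured oxazaborolidinium ion of step 7 is taken to leave the Re face of C3 of trienal 10 open, and the ligand enantiomer of step 13 is the one that leads to the (13R)-epoxide; if either sense is the opposite, the mirror-image catalyst or ligand is used.

Step 1
Reactants: 1 (E)-pent-3-en-2-one
Product: 3 (E)-2-(trimethylsilyloxy)penta-1,3-diene, via lithium dienolate 2 (not isolated)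
Conditions: LiN(iPr)2, THF, −78 °C; Me3SiCl, −78 °C to rt
Reagents that add atoms: chlorotrimethylsilane, C[Si](C)(C)Cl
Why: Kinetic deprotonation of the enone at its methyl group and O-silylation should give the cross-conjugated 2-silyloxydiene (silyl enol ether formation).

Step 2
Reactants: 4 methyl geranate
Product: 5 methyl (2E)-7-chloro-3,7-dimethyloct-2-enoate
Conditions: HCl (gas), CH2Cl2, −20 °C
Reagents that add atoms: hydrogen chloride, Cl
Why: Markovnikov hydrochlorination should occur only at the electron-rich trisubstituted 6,7-alkene, because the 2,3-alkene is deactivated by conjugation with the ester.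

Step 3
Reactants: 5 methyl (2E)-7-chloro-3,7-dimethyloct-2-enoate; 3 (E)-2-(trimethylsilyloxy)penta-1,3-diene
Product: 6 methyl (2E,10E)-3,7,7-trimethyl-9-oxododeca-2,10-dienoate
Conditions: TiCl4, CH2Cl2, −60 °C
Reagents that add atoms: none
Why: Lewis-acid ionisation of the tertiary chloride and capture of the cation by the terminal CH2 of the silyloxydiene (SN1 α-tert-alkylation of a silyl enol ether) should build the gem-dimethyl quaternary carbon (later C4) next to a CH2–CO unit and leave the (E)-propenyl ketone.

Step 4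
Reactants: 6 methyl (2E,10E)-3,7,7-trimethyl-9-oxododeca-2,10-dienoate
Product: 8 methyl (2E,8Z,10E)-3,7,7-trimethyl-9-(triisopropylsilyloxy)dodeca-2,8,10-trienoate, via lithium enolate 7 (not isolated)
Conditions: LiN(SiMe3)2, THF, −78 °C; iPr3SiOTf, −78 to 0 °C
Reagents that add atoms: triisopropylsilyl trifluoromethanesulfonate, CC(C)[Si](OS(=O)(=O)C(F)(F)F)(C(C)C)C(C)C
Why: Kinetic deprotonation of the enone at its saturated α-CH2 (the enoate is not deprotonated by the silylamide) and O-silylation give the 2-silyloxydiene, and the (Z)-enol ether should form because the tert-alkyl substituent avoids allylic 1,3-strain with the propenyl group.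

Step 5
Reactants: 8 methyl (2E,8Z,10E)-3,7,7-trimethyl-9-(triisopropylsilyloxy)dodeca-2,8,10-trienoate
Product: 9 (2E,8Z,10E)-3,7,7-trimethyl-9-(triisopropylsilyloxy)dodeca-2,8,10-trien-1-ol
Conditions: iBu2AlH, CH2Cl2, −78 °C
Reagents that add atoms: none
Why: Hydride 1,2-reduction of the enoate gives the allylic alcohol and leaves the silyl dienol ether untouched.

Step 6
Reactants: 9 (2E,8Z,10E)-3,7,7-trimethyl-9-(triisopropylsilyloxy)dodeca-2,8,10-trien-1-ol
Product: 10 (2E,8Z,10E)-3,7,7-trimethyl-9-(triisopropylsilyloxy)dodeca-2,8,10-trienal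
Conditions: MnO2, CH2Cl2, rt
Reagents that add atoms: none
Why: Neutral allylic oxidation with MnO2 should give the (E)-enal without isomerising the double bond or cleaving the silyl enol ether.

Step 7
Reactants: 10 (2E,8Z,10E)-3,7,7-trimethyl-9-(triisopropylsilyloxy)dodeca-2,8,10-trienal
Product: 12 9β-formyl-4,4,8β,10β-tetramethyl-trans-decalin-6-one (5α-H), via silyl enol ether cycloadduct 11 (not isolated)
Conditions: (R)-3,3-diphenyl-1-(o-tolyl)tetrahydropyrrolo[1,2-c][1,3,2]oxazaborole (20 mol %), HNTf2 (17 mol %), CH2Cl2, −78 to −20 °C; then Bu4NF, AcOH, THF, 0 °C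
Reagents that add atoms: none
Why: The N-protonated oxazaborolidine binds the formyl oxygen and lowers the LUMO of the enal, so that the electron-rich 2-silyloxydiene C5=C6–C7=C8 adds across C9=C10 in a concerted but strongly asynchronous [4+2] cycloaddition in which the nucleophilic enol-ether carbon C5 bonds to the enal β-carbon C10 ahead of C8–C9 (Mukaiyama–Michael-like). The closest known reaction type is the chiral oxazaborolidinium-catalysed intramolecular Diels–Alder reaction of trienals (type 1, 1,7,9-decatriene pattern) together with the reaction of 2-silyloxydienes under the same catalysis. Ring A closes through the C1–C4 tether by the C5–C10 bond (6-exo with respect to the enal double bond), ring B is the cycloaddition ring itself, completed by the C8–C9 bond, and the fluoride work-up turns its silyl enol ether into the C6 ketone. The quaternary centre C10 is controlled by the catalyst, which shields the Si face of the enal β-carbon so that C5 adds to its Re face, while C5, C8 and C9 follow from the endo transition state (formyl group under the diene, tether outside) and the E,Z,E geometry of the triene. The only selectivity the route needs from this step is the facial one at C10, because C9 becomes a ketone in step 8 and C8 and C5 then lie next to the C9 and C6 carbonyl groups and equilibrate, so that exo or cis-fused adducts converge on the same dione. The substrate secures this through the fixed (E)-geometry of the trisubstituted enal inherited from geranate, the (Z)-enol ether that keeps the tether outside the diene, and the formyl group as the only Lewis-basic site for the catalyst.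

Step 8
Reactants: 12 9β-formyl-4,4,8β,10β-tetramethyl-trans-decalin-6-one
Product: 14 4,4,8α,10β-tetramethyl-trans-decalin-6,9-dione, via 8β-methyl dione 13 (not isolated)
Conditions: Cu(OAc)2 (10 mol %), 2,2'-bipyridine, DABCO, O2 (1 atm), DMF, 40 °C
Reagents that add atoms: dioxygen, O=O
Why: Copper-catalysed aerobic deformylation of the α-branched aldehyde (oxygenation of its enol and C–C cleavage to ketone and formate) should excise C11 and give the C9 ketone, and the amine base should equilibrate C8 to the equatorial 8α-methyl epimer and C5 to the trans ring fusion.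

Step 9
Reactants: 14 4,4,8α,10β-tetramethyl-trans-decalin-6,9-dione
Product: 15 6β-hydroxy-4,4,8α,10β-tetramethyl-trans-decalin-9-one
Conditions: Li(s-Bu)3BH, THF, −78 °C; then NaOH, H2O2
Reagents that add atoms: none
Why: The bulky hydride should react only at the C6 carbonyl, which carries a single α-branch, and not at the C9 carbonyl flanked by quaternary C10 and tertiary C8; equatorial delivery from the α face, the β face being blocked by the axial C4 and C10 methyl groups, gives the axial 6β-alcohol (trialkylborohydride reduction).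

Step 10
Reactants: 15 6β-hydroxy-4,4,8α,10β-tetramethyl-trans-decalin-9-one
Product: 16 4,4,8α,10β-tetramethyl-9-methylene-trans-decalin-6β-ol
Conditions: Ph3PCH3Br, KOtBu (excess), toluene, 90 °C
Reagents that add atoms: methyltriphenylphosphonium bromide, C[P+](c1ccccc1)(c1ccccc1)c1ccccc1.[Br-]
Why: Wittig methylenation at elevated temperature should convert the hindered C9 ketone into the exocyclic alkene (new C11), the free hydroxyl being carried as its alkoxide and C8 staying at its thermodynamic configuration.

Step 11
Reactants: 16 4,4,8α,10β-tetramethyl-9-methylene-trans-decalin-6β-ol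
Product: 17 9α,11-epoxide of 16 (spiro-oxirane, oxygen on the α face, C11 on the β face)
Conditions: mCPBA, NaHCO3, CH2Cl2, 0 °C
Reagents that add atoms: 3-chloroperoxybenzoic acid, OOC(=O)c1cccc(Cl)c1
Why: Prilezhaev epoxidation of the exocyclic alkene from the α face, anti to the adjacent axial C10 methyl group, should fix the C9–O bond in the 9α configuration.

Step 12
Reactants: 17 9α,11-epoxide of 16; 18 3-methylbut-3-en-1-ol (isoprenol)
Product: 20 labd-13(16)-ene-6β,9α,15-triol, via dilithio-isoprenol 19 (not isolated)
Conditions: 18 (4 equiv), n-BuLi (8 equiv), TMEDA, Et2O–hexane, 0 °C to rt; then 17, THF, −30 °C to rt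
Reagents that add atoms: none
Why: The 2-substituted allyllithium formed by double deprotonation of isoprenol should open the spiro-epoxide at its CH2 terminus (SN2 epoxide opening), forming C11–C12 and setting free the tertiary 9α-hydroxyl without touching C9.

Step 13
Reactants: 20 labd-13(16)-ene-6β,9α,15-triol
Product: 22 (13S)-9α,13-epoxylabdane-6β,15,16-triol, via 13,16-epoxy triol 21 (not isolated)
Conditions: Hf(OtBu)4 (10 mol %), chiral C2-symmetric bishydroxamic acid ligand (11 mol %), cumene hydroperoxide, DMPU, MgO, toluene, 0 °C; then CSA (10 mol %), CH2Cl2, 0 °C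
Reagents that add atoms: cumene hydroperoxide, CC(C)(OO)c1ccccc1
Why: Hydroxyl-directed catalytic asymmetric epoxidation of the homoallylic alcohol (the primary C15 hydroxyl binds the metal) should give the (13R)-epoxide under ligand control, and acid-promoted 5-exo opening at the tertiary carbon by the 9α-hydroxyl with inversion then closes the tetrahydrofuran and sets C13.

Step 14
Reactants: 22 (13S)-9α,13-epoxylabdane-6β,15,16-triol
Product: 25 (13S)-9α,13-epoxy-6β-hydroxylabdan-16,15-olide, via hydroxy aldehyde 23 (not isolated), via lactol 24 (not isolated)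
Conditions: TEMPO (20 mol %), PhI(OAc)2 (2.5 equiv), CH2Cl2, rt
Reagents that add atoms: none
Why: The oxoammonium oxidant should take the unhindered primary C15 alcohol in preference to the neopentyl C16 alcohol and the hindered secondary C6 alcohol, after which the aldehyde closes onto the C16 hydroxyl and the lactol is oxidised to the γ-lactone with its carbonyl at C15 (TEMPO oxidative lactonisation of a 1,4-diol).

Step 15
Reactants: 25 (13S)-9α,13-epoxy-6β-hydroxylabdan-16,15-olide
Product: 26 target
Conditions: Ac2O, DMAP (cat.), pyridine, rt to 40 °C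
Reagents that add atoms: acetic anhydride, CC(=O)OC(C)=O
Why: DMAP-catalysed acylation should esterify the only remaining, axial hydroxyl group with retention at C6, the weakly basic medium avoiding β-elimination of the C13 ether oxygen.

Compound list
1 | (E)-pent-3-en-2-one | C/C=C/C(C)=O | starting material
2 | lithium (E)-penta-1,3-dien-2-olate | [Li]OC(=C)/C=C/C | intermediate
3 | (E)-2-(trimethylsilyloxy)penta-1,3-diene | C/C=C/C(=C)O[Si](C)(C)C | intermediate
4 | methyl geranate, methyl (2E)-3,7-dimethylocta-2,6-dienoate | COC(=O)/C=C(\C)CCC=C(C)C | starting material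
5 | methyl (2E)-7-chloro-3,7-dimethyloct-2-enoate | COC(=O)/C=C(\C)CCCC(C)(C)Cl | intermediate
6 | methyl (2E,10E)-3,7,7-trimethyl-9-oxododeca-2,10-dienoate | COC(=O)/C=C(\C)CCCC(C)(C)CC(=O)/C=C/C | intermediate
7 | lithium (8Z)-enolate of 6 | COC(=O)/C=C(\C)CCCC(C)(C)/C=C(\O[Li])/C=C/C | intermediate
8 | methyl (2E,8Z,10E)-3,7,7-trimethyl-9-(triisopropylsilyloxy)dodeca-2,8,10-trienoate | COC(=O)/C=C(\C)CCCC(C)(C)/C=C(\O[Si](C(C)C)(C(C)C)C(C)C)/C=C/C | intermediate
9 | (2E,8Z,10E)-3,7,7-trimethyl-9-(triisopropylsilyloxy)dodeca-2,8,10-trien-1-ol | OC/C=C(\C)CCCC(C)(C)/C=C(\O[Si](C(C)C)(C(C)C)C(C)C)/C=C/C | intermediate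
10 | (2E,8Z,10E)-3,7,7-trimethyl-9-(triisopropylsilyloxy)dodeca-2,8,10-trienal | O=C/C=C(\C)CCCC(C)(C)/C=C(\O[Si](C(C)C)(C(C)C)C(C)C)/C=C/C | intermediate
11 | cycloadduct: 9β-formyl-4,4,8β,10β-tetramethyl-6-(triisopropylsilyloxy)-trans-octal-6-ene (5α-H, 8α-H, 9α-H) | O=C[C@H]1[C@@H](C)C=C(O[Si](C(C)C)(C(C)C)C(C)C)[C@H]2C(C)(C)CCC[C@]12C | intermediate
12 | 9β-formyl-4,4,8β,10β-tetramethyl-trans-decalin-6-one (5α-H) | O=C[C@H]1[C@@H](C)CC(=O)[C@H]2C(C)(C)CCC[C@]12C | intermediate
13 | 4,4,8β,10β-tetramethyl-trans-decalin-6,9-dione | O=C1[C@@H](C)CC(=O)[C@H]2C(C)(C)CCC[C@]12C | intermediate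
14 | 4,4,8α,10β-tetramethyl-trans-decalin-6,9-dione (5α-H) | O=C1[C@H](C)CC(=O)[C@H]2C(C)(C)CCC[C@]12C | intermediate
15 | 6β-hydroxy-4,4,8α,10β-tetramethyl-trans-decalin-9-one | O=C1[C@H](C)C[C@@H](O)[C@H]2C(C)(C)CCC[C@]12C | intermediate
16 | 4,4,8α,10β-tetramethyl-9-methylene-trans-decalin-6β-ol | C=C1[C@H](C)C[C@@H](O)[C@H]2C(C)(C)CCC[C@]12C | intermediate
17 | 9α,11-epoxide of 16 (spiro-oxirane, O α, C11 β) | C1O[C@@]12[C@H](C)C[C@@H](O)[C@H]3C(C)(C)CCC[C@]23C | intermediate
18 | 3-methylbut-3-en-1-ol (isoprenol) | CC(=C)CCO | starting material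
19 | dilithio-isoprenol, lithium 3-(lithiomethyl)but-3-en-1-olate | [Li]CC(=C)CCO[Li] | intermediate
20 | labd-13(16)-ene-6β,9α,15-triol | OCCC(=C)CC[C@@]1(O)[C@H](C)C[C@@H](O)[C@H]2C(C)(C)CCC[C@]12C | intermediate
21 | (13R)-13,16-epoxylabdane-6β,9α,15-triol | OCC[C@@]1(CO1)CC[C@@]2(O)[C@H](C)C[C@@H](O)[C@H]3C(C)(C)CCC[C@]23C | intermediate
22 | (13S)-9α,13-epoxylabdane-6β,15,16-triol | OCC[C@]1(CO)CC[C@@]2(O1)[C@H](C)C[C@@H](O)[C@H]3C(C)(C)CCC[C@]23C | intermediate
23 | (13S)-9α,13-epoxy-6β,16-dihydroxylabdan-15-al | O=CC[C@]1(CO)CC[C@@]2(O1)[C@H](C)C[C@@H](O)[C@H]3C(C)(C)CCC[C@]23C | intermediate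
24 | (13S)-9α,13:15,16-diepoxylabdane-6β,15-diol (lactol, C15 epimers) | OC1C[C@]2(CO1)CC[C@@]3(O2)[C@H](C)C[C@@H](O)[C@H]4C(C)(C)CCC[C@]34C | intermediate
25 | (13S)-9α,13-epoxy-6β-hydroxylabdan-16,15-olide | O=C1C[C@]2(CO1)CC[C@@]3(O2)[C@H](C)C[C@@H](O)[C@H]4C(C)(C)CCC[C@]34C | intermediate
26 | (5S,6R,8R,9R,10S,13S)-6-acetoxy-9,13-epoxylabdan-16,15-olide | CC(=O)O[C@@H]1C[C@@H](C)[C@]2(CC[C@]3(COC(=O)C3)O2)[C@@]2(C)CCCC(C)(C)[C@H]12 | target

Total step count: 15. Longest linear sequence: 14 steps (steps 2–15, from methyl geranate 4).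

Steps most likely to fail

Step 7. The strongly acidic catalyst may protodesilylate the dienol ether before the congested C5–C10 bond forms, or the β,β-disubstituted enal may be attacked with poor facial discrimination at C10. Fallback (resolution in place of asymmetric catalysis): from 10 the cycloaddition is promoted by stoichiometric Me2AlCl (CH2Cl2, −78 to −20 °C, Bu4NF/AcOH work-up), which should give 12 as the racemate. Steps 8–10 are run unchanged and the racemic alcohol is esterified with (S)-2-methoxy-2-phenylacetic acid (DCC, DMAP, CH2Cl2). The diastereomeric esters are separated by chromatography and the (S)-O-methylmandelate of 16 F1 is cleaved with LiOH (THF/MeOH/H2O), which comes back to the route at 16.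

Step 13. The tertiary C9 hydroxyl may compete with the C15 hydroxyl for the metal and erode the facial selectivity at the 1,1-disubstituted alkene, or the acid-promoted opening may take an SN1 course and lose the C13 configuration. Fallback (Sharpless asymmetric epoxidation of an allylic alcohol, then one-carbon homologation), setting out from 17:
- The dianion of 2-methylprop-2-en-1-ol (n-BuLi, TMEDA) should open 17 to 15-norlabd-13-ene-6β,9α,16-triol F2.
- Ti(OiPr)4, L-(+)-diethyl tartrate and t-BuOOH (CH2Cl2, −20 °C) should give the (13S)-13,14-epoxide F3.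
- t-BuPh2SiCl and imidazole should protect the C16 hydroxyl as the silyl ether F4.
- CSA should close the tetrahydrofuran by attack of the 9α-hydroxyl at C13 with inversion, giving the C14 alcohol F5.
- TEMPO/PhI(OAc)2 should give the aldehyde F6, and Ph3P=CHOMe the methyl enol ether F7.
- Bu4NF followed by aqueous HCl in THF should give the lactol, which comes back to the route at 24 and is oxidised to 25 by the reagent of step 14.

Step 12. The allyllithium may act as a base and isomerise the epoxide to an allylic alcohol, or the C6 alkoxide may open the epoxide intramolecularly before the hindered CH2 is attacked. Fallback (radical instead of polar C11–C12 bond formation): from 17, MgI2 (Et2O, 0 °C) should open the epoxide to the iodohydrin 11-iodo-4,4,8α,10β-tetramethyl-9β-methyl-trans-decalin-6β,9α-diol F8. Dianion 19 is quenched with Bu3SnCl to give 3-[(tributylstannyl)methyl]but-3-en-1-ol F9. Radical allylation of F8 with F9 (AIBN, benzene, 80 °C) should then come back to the route at 20.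

Further compounds
F1 | step 7 | (S)-O-methylmandelate of 16 | C=C1[C@H](C)C[C@@H](OC(=O)[C@@H](OC)c2ccccc2)[C@H]2C(C)(C)CCC[C@]12C
F2 | step 13 | 15-norlabd-13-ene-6β,9α,16-triol | OCC(=C)CC[C@@]1(O)[C@H](C)C[C@@H](O)[C@H]2C(C)(C)CCC[C@]12C
F3 | step 13 | (13S)-13,14-epoxy-15-norlabdane-6β,9α,16-triol | OC[C@]1(CO1)CC[C@@]2(O)[C@H](C)C[C@@H](O)[C@H]3C(C)(C)CCC[C@]23C
F4 | step 13 | 16-O-tert-butyldiphenylsilyl ether of F3 | CC(C)(C)[Si](OC[C@]1(CO1)CC[C@@]2(O)[C@H](C)C[C@@H](O)[C@H]3C(C)(C)CCC[C@]23C)(c1ccccc1)c1ccccc1
F5 | step 13 | 9α,13-epoxy-16-(tert-butyldiphenylsilyloxy)-15-norlabdane-6β,14-diol (C13 as in 26) | OC[C@]1(CO[Si](c2ccccc2)(c2ccccc2)C(C)(C)C)CC[C@@]2(O1)[C@H](C)C[C@@H](O)[C@H]3C(C)(C)CCC[C@]23C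
F6 | step 13 | 9α,13-epoxy-6β-hydroxy-16-(tert-butyldiphenylsilyloxy)-15-norlabdan-14-al | O=C[C@]1(CO[Si](c2ccccc2)(c2ccccc2)C(C)(C)C)CC[C@@]2(O1)[C@H](C)C[C@@H](O)[C@H]3C(C)(C)CCC[C@]23C
F7 | step 13 | 9α,13-epoxy-15-methoxy-16-(tert-butyldiphenylsilyloxy)labd-14-en-6β-ol | COC=C[C@]1(CO[Si](c2ccccc2)(c2ccccc2)C(C)(C)C)CC[C@@]2(O1)[C@H](C)C[C@@H](O)[C@H]3C(C)(C)CCC[C@]23C
F8 | step 12 | iodohydrin, 9β-(iodomethyl)-4,4,8α,10β-tetramethyl-trans-decalin-6β,9α-diol | IC[C@@]1(O)[C@H](C)C[C@@H](O)[C@H]2C(C)(C)CCC[C@]12C
F9 | step 12 | 3-[(tributylstannyl)methyl]but-3-en-1-ol | CCCC[Sn](CCCC)(CCCC)CC(=C)CCO
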